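A direct plan would condense a ring A acetophenone carrying one ortho-OH as a prenyl ether with the ring B aldehyde A1 to the chalcone A2, close ring C by oxa-Michael addition to the racemic 5-O-prenyl flavanone A3, shift the prenyl group from O-5 to C-8 and then separate the enantiomers. Its weakest steps would be:
(a) the oxa-Michael closure of ring C, which would create C-2 with no control, so that a kinetic resolution (and an acylation needed only for it) would discard at least half of the most advanced material;
(b) the Claisen–Cope prenyl shift, a long Lewis-acid thermolysis that would be run on the complete, acid- and heat-sensitive skeleton;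
(c) the making of A1, which would take some seven steps (chromanone, silylation, reduction, dehydration, desilylation, formylation, protection) for one small arene.

**Plan of the new route**
The retrosynthesis cuts C2–C1' (ring C to ring B) first, then C8–prenyl, and only then ring C (back to a symmetric acetophenone plus one carbon); ring D is cut at O–CMe2 and C4a–C4.
Rings arise in the order: ring C on ring A (a chromone), ring D on ring B (a chromene), then union of the two bicycles.
Enabling feature: C-2 is the β-carbon of the vinylogous ester O1–C2=C3–C4=O of ring C and bears only H and the ring B aryl group, so a flat, achiral chromone can accept ring B at C-2 face-selectively under catalyst control.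
Ring C is closed while the two ortho-OH groups are still equivalent and C-8 is then marked by iodination, so neither a 6-/8-prenyl choice nor a sigmatropic prenyl shift occurs. No ring closure creates a stereocentre, so nothing is resolved, and the chromene fragment takes three steps via an ortho-quinone methide.

Key step: step 8

Assumption: the (S)-biaryl bisphosphine is taken to deliver the aryl group to the same enone face as (S)-BINAP does with cyclohex-2-enone, which corresponds to (2S) here; should the sense prove opposite, the (R)-ligand is used.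
Ring letters: A = benzo ring of the chromanone, C = pyranone ring, B = aryl ring at C-2, D = dimethylpyran ring fused to ring B. MEM = (2-methoxyethoxy)methyl; cod = cycloocta-1,5-diene; dppf = 1,1'-bis(diphenylphosphino)ferrocene.

**Route**

Step 1
Reactants: 1 2,6-dihydroxy-4-methoxyacetophenone
Product: 3 5-hydroxy-7-methoxy-4H-chromen-4-one, via enaminone 2 (not isolated)
Conditions: Me2NCH(OMe)2 (1.5 equiv), toluene, 90 °C; then conc. HCl, CH2Cl2, 40 °C
Reagents that add atoms: N,N-dimethylformamide dimethyl acetal, COC(OC)N(C)C
Why: Enaminone route to chromones: the amide acetal condenses with the methyl ketone and acid then promotes conjugate addition of an ortho-OH with loss of dimethylamine, closing ring C; the two OH groups of 1 are equivalent, so only one chromone can form and no stereocentre arises.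

Step 2
Reactants: 3 5-hydroxy-7-methoxy-4H-chromen-4-one
Product: 4 7-methoxy-5-[(2-methoxyethoxy)methoxy]-4H-chromen-4-one
Conditions: NaH, THF/DMF, 0 °C; MEMCl, 0 °C to rt
Reagents that add atoms: 2-methoxyethoxymethyl chloride, COCCOCCl
Why: Williamson O-alkylation of the chelated 5-OH through its sodium phenoxide gives a base-stable acetal ether, needed so that iodination goes to C-8 instead of ortho to a free OH and so that no chelating OH flanks the ketone in steps 4 and 8.

Step 3
Reactants: 4 7-methoxy-5-[(2-methoxyethoxy)methoxy]-4H-chromen-4-one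
Product: 5 8-iodo-7-methoxy-5-[(2-methoxyethoxy)methoxy]-4H-chromen-4-one
Conditions: NIS (1.1 equiv), DMF, 0 °C to rt, dark
Reagents that add atoms: N-iodosuccinimide, O=C1CCC(=O)N1I
Why: Electrophilic aromatic iodination under neutral conditions should go to C-8, which with O-5 alkylated is the most activated and least hindered position of ring A (ortho to 7-OMe and to O-1, para to O-5), whereas C-6 lies between two alkoxy groups and C-3 of the enone is far less nucleophilic.

Step 4
Reactants: 5 8-iodo-7-methoxy-5-[(2-methoxyethoxy)methoxy]-4H-chromen-4-one; 6 4,4,5,5-tetramethyl-2-(3-methylbut-2-enyl)-1,3,2-dioxaborolane (prenylboronic acid pinacol ester)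
Product: 7 7-methoxy-5-[(2-methoxyethoxy)methoxy]-8-(3-methylbut-2-enyl)-4H-chromen-4-one
Conditions: PdCl2(dppf) (5 mol %), CsF (3 equiv), THF, 65 °C
Reagents that add atoms: none
Why: Suzuki–Miyaura cross-coupling of the aryl iodide with the allylic boronate, in which the prenylpalladium intermediate should eliminate reductively at its unsubstituted terminus, away from the two ortho substituents, to give the linear prenyl group, while anhydrous fluoride activation spares the base-sensitive pyranone.

Step 5
Reactants: 8 4-bromobenzene-1,3-diol (4-bromoresorcinol); 9 3-methylbut-2-enal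
Product: 11 6-bromo-2,2-dimethyl-2H-chromen-7-ol, via ortho-quinone methide 10 (not isolated)
Conditions: ethylenediammonium diacetate (10 mol %), toluene, reflux, Dean–Stark
Reagents that add atoms: none
Why: Amine-catalysed chromenylation of a phenol: Knoevenagel-type C-alkylation at C-6 of the resorcinol (ortho to one OH, para to the other, the usual site of electrophilic attack on 4-substituted resorcinols), loss of water to ortho-quinone methide 10 and oxa-6π electrocyclisation close ring D together with its C–C bond to ring B, without a stereocentre.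

Step 6
Reactants: 11 6-bromo-2,2-dimethyl-2H-chromen-7-ol
Product: 12 6-bromo-7-[(2-methoxyethoxy)methoxy]-2,2-dimethyl-2H-chromene
Conditions: MEMCl, i-Pr2NEt, CH2Cl2, 0 °C to rt
Reagents that add atoms: 2-methoxyethoxymethyl chloride, COCCOCCl
Why: O-alkylation to an acetal ether that tolerates n-BuLi (a silyl ether could migrate from O to C in the aryllithium), is small next to the future boron atom and leaves under the same acid as the 5-O-MEM group.

Step 7
Reactants: 12 6-bromo-7-[(2-methoxyethoxy)methoxy]-2,2-dimethyl-2H-chromene
Product: 15 {7-[(2-methoxyethoxy)methoxy]-2,2-dimethyl-2H-chromen-6-yl}boronic acid, via aryllithium 13 (not isolated), via lithium triisopropoxyborate 14 (not isolated)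
Conditions: n-BuLi (1.05 equiv), THF, −78 °C; B(Oi-Pr)3, −78 to 0 °C; cold 1 M HCl to pH 5–6
Reagents that add atoms: triisopropyl borate, CC(C)OB(OC(C)C)OC(C)C; water, O
Why: Bromine–lithium exchange, faster than any deprotonation and helped by chelation of lithium by the MEM oxygens, followed by trapping with the borate and mild hydrolysis to the boronic acid.

Step 8
Reactants: 7 7-methoxy-5-[(2-methoxyethoxy)methoxy]-8-(3-methylbut-2-enyl)-4H-chromen-4-one; 15 {7-[(2-methoxyethoxy)methoxy]-2,2-dimethyl-2H-chromen-6-yl}boronic acid
Product: 16 (2S)-7-methoxy-5-[(2-methoxyethoxy)methoxy]-2-{7-[(2-methoxyethoxy)methoxy]-2,2-dimethyl-2H-chromen-6-yl}-8-(3-methylbut-2-enyl)chroman-4-one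
Conditions: [Rh(OH)(cod)]2 (1.5 mol %), (S)-6,6'-dimethoxy-2,2'-bis[bis(3,4,5-trifluorophenyl)phosphino]-1,1'-biphenyl (3.3 mol %), 15 (2.5 equiv, in portions), toluene/H2O (10:1), 25 °C
Reagents that add atoms: none
Why: Hayashi–Miyaura asymmetric 1,4-addition, the closest known case being the rhodium/bisphosphine addition of arylboronic acids to chromones that gives flavanones: 15 transmetalates to the hydroxorhodium complex, the aryl–rhodium species adds syn across C2=C3 of 7 with the aryl group going to C-2, and water protonates the oxa-π-allyl rhodium enolate at C-3 and returns the hydroxo complex. No ring is closed; the step forms the C2–C1' bond between the finished bicycles A/C and B/D. C-2, the only stereocentre, is set by the chiral bisphosphine alone, which should shield the Si face of the flat, achiral chromone so that the aryl group enters on the Re face (O1 > C3 > H), giving (2S). The step needs 1,4- over 1,2-addition and no retro-oxa-Michael opening of the product: no base is added, the electron-poor ligand allows room temperature, and the 5-O-MEM group flanks the ketone. It also needs chemoselectivity for the enone over the prenyl and chromene C=C bonds, which aryl–rhodium species should not carbometalate under these conditions; the ortho-MEM-oxy group slows transmetalation, which is met by the excess of 15.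

Step 9
Reactants: 16 (2S)-7-methoxy-5-[(2-methoxyethoxy)methoxy]-2-{7-[(2-methoxyethoxy)methoxy]-2,2-dimethyl-2H-chromen-6-yl}-8-(3-methylbut-2-enyl)chroman-4-one
Product: 18 maackiaflavanone A [(2S)-5-hydroxy-2-(7-hydroxy-2,2-dimethyl-2H-chromen-6-yl)-7-methoxy-8-(3-methylbut-2-enyl)chroman-4-one], via 5-hydroxy mono-MEM ether 17 (not isolated)
Conditions: HCl (ca. 1 M in MeOH), THF, 0 °C to rt; pH 7 phosphate buffer
Reagents that add atoms: none
Why: Acid-catalysed acetal exchange with methanol should remove both MEM groups (the one at O-5, peri to the carbonyl, first); the 8-prenyl group has no free ortho-OH to cyclise onto, and mild acid at or below rt avoids the base-induced retro-oxa-Michael opening that racemises flavanones, so (2S) should be kept.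

**Compound list**
1 | 2,6-dihydroxy-4-methoxyacetophenone | CC(=O)c1c(O)cc(OC)cc1O | starting material
2 | (E)-1-(2,6-dihydroxy-4-methoxyphenyl)-3-(dimethylamino)prop-2-en-1-one (not isolated) | CN(C)/C=C/C(=O)c1c(O)cc(OC)cc1O | intermediate
3 | 5-hydroxy-7-methoxy-4H-chromen-4-one | COc1cc(O)c2c(=O)ccoc2c1 | intermediate
4 | 7-methoxy-5-[(2-methoxyethoxy)methoxy]-4H-chromen-4-one | COCCOCOc1cc(OC)cc2occc(=O)c12 | intermediate
5 | 8-iodo-7-methoxy-5-[(2-methoxyethoxy)methoxy]-4H-chromen-4-one | COCCOCOc1cc(OC)c(I)c2occc(=O)c12 | intermediate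
6 | 4,4,5,5-tetramethyl-2-(3-methylbut-2-enyl)-1,3,2-dioxaborolane | CC(C)=CCB1OC(C)(C)C(C)(C)O1 | starting material
7 | 7-methoxy-5-[(2-methoxyethoxy)methoxy]-8-(3-methylbut-2-enyl)-4H-chromen-4-one | COCCOCOc1cc(OC)c(CC=C(C)C)c2occc(=O)c12 | intermediate
8 | 4-bromobenzene-1,3-diol | Oc1ccc(Br)c(O)c1 | starting material
9 | 3-methylbut-2-enal | CC(C)=CC=O | starting material
10 | 4-bromo-3-hydroxy-6-(3-methylbut-2-en-1-ylidene)cyclohexa-2,4-dien-1-one (not isolated) | O=C1C=C(O)C(Br)=CC1=CC=C(C)C | intermediate
11 | 6-bromo-2,2-dimethyl-2H-chromen-7-ol | CC1(C)C=Cc2cc(Br)c(O)cc2O1 | intermediate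
12 | 6-bromo-7-[(2-methoxyethoxy)methoxy]-2,2-dimethyl-2H-chromene | COCCOCOc1cc2c(cc1Br)C=CC(C)(C)O2 | intermediate
13 | {7-[(2-methoxyethoxy)methoxy]-2,2-dimethyl-2H-chromen-6-yl}lithium (not isolated) | [Li]c1cc2c(cc1OCOCCOC)OC(C)(C)C=C2 | intermediate
14 | lithium triisopropoxy{7-[(2-methoxyethoxy)methoxy]-2,2-dimethyl-2H-chromen-6-yl}borate (not isolated) | [Li+].CC(C)O[B-](OC(C)C)(OC(C)C)c1cc2c(cc1OCOCCOC)OC(C)(C)C=C2 | intermediate
15 | {7-[(2-methoxyethoxy)methoxy]-2,2-dimethyl-2H-chromen-6-yl}boronic acid | COCCOCOc1cc2c(cc1B(O)O)C=CC(C)(C)O2 | intermediate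
16 | (2S)-7-methoxy-5-[(2-methoxyethoxy)methoxy]-2-{7-[(2-methoxyethoxy)methoxy]-2,2-dimethyl-2H-chromen-6-yl}-8-(3-methylbut-2-enyl)chroman-4-one | COc1cc(OCOCCOC)c2c(c1CC=C(C)C)O[C@H](c1cc3c(cc1OCOCCOC)OC(C)(C)C=C3)CC2=O | intermediate
17 | (2S)-5-hydroxy-7-methoxy-2-{7-[(2-methoxyethoxy)methoxy]-2,2-dimethyl-2H-chromen-6-yl}-8-(3-methylbut-2-enyl)chroman-4-one (not isolated) | COc1cc(O)c2c(c1CC=C(C)C)O[C@H](c1cc3c(cc1OCOCCOC)OC(C)(C)C=C3)CC2=O | intermediate
18 | maackiaflavanone A, (2S) | COc1cc(O)c2c(c1CC=C(C)C)O[C@H](c1cc3c(cc1O)OC(C)(C)C=C3)CC2=O | target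

**Count and risks**
Total: 9 steps. Longest linear sequence: 6 steps (steps 1, 2, 3, 4, 8, 9); the ring B/D fragment takes 3 steps (5, 6, 7).

Steps most likely to fail:

1. Step 8. The ortho-alkoxy, electron-rich boronic acid may transmetalate and insert so slowly that protodeboronation wins, or the facial selectivity at C-2 may be insufficient. Fallback, setting out from 7 and 15: a palladium-catalysed oxidative Heck-type arylation of C-2 (Pd(OCOCF3)2, 1,4-benzoquinone, dioxane/DMSO, 60 °C) would give the achiral flavone 7-methoxy-5-[(2-methoxyethoxy)methoxy]-2-{7-[(2-methoxyethoxy)methoxy]-2,2-dimethyl-2H-chromen-6-yl}-8-(3-methylbut-2-enyl)-4H-chromen-4-one F1. An enantioselective copper hydride 1,4-reduction (Cu(OAc)2, DTBM-SEGPHOS of the hand found to give (2S), (EtO)2MeSiH, t-BuOH, toluene, 0 °C) would then set C-2 by hydride delivery and return to 16.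

2. Step 5. C-alkylation may occur at C-2 of the resorcinol, between the two OH groups, or a second annulation may follow, eroding regiochemical purity. Fallback, setting out from 8: Friedel–Crafts acylation and oxa-Michael closure with 3-methylbut-2-enoic acid (P2O5, MeSO3H, 70 °C) would give 6-bromo-7-hydroxy-2,2-dimethylchroman-4-one F2. Reduction (NaBH4, MeOH, 0 °C) would give 6-bromo-2,2-dimethylchromane-4,7-diol F3, and acid-catalysed dehydration (p-TsOH, toluene, 80 °C) would return to 11.

3. Step 4. Reductive elimination may occur at the substituted allyl terminus (reverse prenyl), or fluoride or adventitious hydroxide may open the pyranone. Fallback, setting out from 5: coupling with 4,4,5,5-tetramethyl-2-(prop-2-enyl)-1,3,2-dioxaborolane (PdCl2(dppf), CsF, THF, 65 °C), whose allyl group has equivalent termini, would give 7-methoxy-5-[(2-methoxyethoxy)methoxy]-8-(prop-2-enyl)-4H-chromen-4-one F4. Olefin cross-metathesis with 2-methylbut-2-ene (second-generation Grubbs catalyst, CH2Cl2, 40 °C) would return to 7.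

**Further compounds**
F1 | step 8 | 7-methoxy-5-[(2-methoxyethoxy)methoxy]-2-{7-[(2-methoxyethoxy)methoxy]-2,2-dimethyl-2H-chromen-6-yl}-8-(3-methylbut-2-enyl)-4H-chromen-4-one | COc1cc(OCOCCOC)c2c(=O)cc(-c3cc4c(cc3OCOCCOC)OC(C)(C)C=C4)oc2c1CC=C(C)C
F2 | step 5 | 6-bromo-7-hydroxy-2,2-dimethylchroman-4-one | CC1(C)CC(=O)c2cc(Br)c(O)cc2O1
F3 | step 5 | (±)-6-bromo-2,2-dimethylchromane-4,7-diol | CC1(C)CC(O)c2cc(Br)c(O)cc2O1
F4 | step 4 | 7-methoxy-5-[(2-methoxyethoxy)methoxy]-8-(prop-2-enyl)-4H-chromen-4-one | C=CCc1c(OC)cc(OCOCCOC)c2c(=O)ccoc12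
A1 | direct plan | 7-(methoxymethoxy)-2,2-dimethyl-2H-chromene-6-carbaldehyde | CC1(C)C=Cc2cc(C=O)c(OCOC)cc2O1
A2 | direct plan | (E)-1-[2-hydroxy-4-methoxy-6-(3-methylbut-2-enyloxy)phenyl]-3-[7-(methoxymethoxy)-2,2-dimethyl-2H-chromen-6-yl]prop-2-en-1-one | COc1cc(O)c(C(=O)/C=C/c2cc3c(cc2OCOC)OC(C)(C)C=C3)c(OCC=C(C)C)c1
A3 | direct plan | (±)-7-methoxy-2-[7-(methoxymethoxy)-2,2-dimethyl-2H-chromen-6-yl]-5-(3-methylbut-2-enyloxy)chroman-4-one | COc1cc(OCC=C(C)C)c2c(c1)OC(c1cc3c(cc1OCOC)OC(C)(C)C=C3)CC2=O
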